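**Retrosynthetic overview**
- The target is reached by mild saponification of an (S)-3-butylphthalide; this lactone is the only ring made in the route (ring A and ring B are bought as benzene rings), and it is opened after hydrogenolysis of three benzyl ethers.
- The tribenzyl phthalide comes from a 2-aryloxy-4-benzyloxybenzoic acid and pentanal by a new enantioselective carboxylate-directed C–H addition/lactonization, which makes the C–C bond, the lactone ring and the (S)-centre in one step.
- The diaryl ether acid comes from an Ullmann C–O coupling of the ring A phenol with a ring B 2-bromobenzoate (from 2-bromo-4-hydroxybenzoic acid), then ester hydrolysis.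
- The ring A phenol comes from olivetol by O-benzylation, Vilsmeier–Haack formylation next to the pentyl chain and Dakin-type oxidation.

Assumption: the target is wanted as the free (S)-hydroxy acid and not as its lactone; Cpx is C29H23O2, the cyclopentadienyl ligand fused through two CH2 groups to the 2,2'-positions of 3,3'-dimethoxy-1,1'-binaphthyl; the sense of induction of the new catalyst is not asserted.

**Step 1**
Reactants: 1 olivetol (5-pentylbenzene-1,3-diol)
Product: 2 1,3-bis(benzyloxy)-5-pentylbenzene
Conditions: BnBr (2.4 equiv), K2CO3 (3 equiv), DMF, 60 °C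
Reagents that add atoms: benzyl bromide, BrCc1ccccc1
Why: Williamson ether synthesis on both phenols; benzyl is chosen so that all phenols can be freed at the end by neutral hydrogenolysis.

**Step 2**
Reactants: 2 1,3-bis(benzyloxy)-5-pentylbenzene
Product: 4 2,4-bis(benzyloxy)-6-pentylbenzaldehyde, via aryl iminium chloride 3 (not isolated)
Conditions: POCl3 (1.5 equiv), DMF, 0 °C to 70 °C; then H2O, 0 °C to rt
Reagents that add atoms: N,N-dimethylformamide, CN(C)C=O; water, O
Why: Vilsmeier–Haack formylation goes para to one benzyloxy group and next to the pentyl chain, not into the crowded position between the two benzyloxy groups, as is usual for orcinol-type diethers.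

**Step 3**
Reactants: 4 2,4-bis(benzyloxy)-6-pentylbenzaldehyde
Product: 6 2,4-bis(benzyloxy)-6-pentylphenol, via aryl formate 5 (not isolated)
Conditions: mCPBA (1.3 equiv), CH2Cl2, 0 °C to rt; aq Na2S2O3/NaHCO3 wash; then K2CO3 (0.2 equiv), MeOH, rt
Reagents that add atoms: mCPBA (3-chloroperoxybenzoic acid), OOC(=O)c1cccc(Cl)c1
Why: Baeyer–Villiger (Dakin-type) oxidation, in which the electron-rich aryl group migrates to oxygen, followed by mild methanolysis of the formate to the hindered phenol.

**Step 4**
Reactants: 7 2-bromo-4-hydroxybenzoic acid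
Product: 8 benzyl 4-(benzyloxy)-2-bromobenzoate
Conditions: BnBr (2.3 equiv), K2CO3 (3 equiv), DMF, 60 °C
Reagents that add atoms: benzyl bromide, BrCc1ccccc1
Why: Williamson-type SN2 alkylation of phenoxide and carboxylate in one operation; the benzyl ester masks the acid during the copper-catalysed step.

**Step 5**
Reactants: 6 2,4-bis(benzyloxy)-6-pentylphenol; 8 benzyl 4-(benzyloxy)-2-bromobenzoate
Product: 9 benzyl 4-(benzyloxy)-2-[2,4-bis(benzyloxy)-6-pentylphenoxy]benzoate
Conditions: CuI (10 mol %), picolinic acid (20 mol %), K3PO4 (2 equiv), DMSO, 90 °C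
Reagents that add atoms: none
Why: Ullmann diaryl ether coupling under CuI/picolinic acid conditions that tolerate ortho-substituted phenols, with the ortho ester activating the C–Br bond; 90 °C is kept as the ceiling to avoid benzyl transfer from the ester.

**Step 6**
Reactants: 9 benzyl 4-(benzyloxy)-2-[2,4-bis(benzyloxy)-6-pentylphenoxy]benzoate
Product: 10 4-(benzyloxy)-2-[2,4-bis(benzyloxy)-6-pentylphenoxy]benzoic acid
Conditions: LiOH·H2O (5 equiv), THF/MeOH/H2O 3:1:1, 50 °C; then 1 M HCl to pH 2–3
Reagents that add atoms: lithium hydroxide, [Li+].[OH-]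
Why: ester saponification by acyl–oxygen cleavage; the benzyl ethers and the diaryl ether are inert to hydroxide.

**Step 7**
Reactants: 10 4-(benzyloxy)-2-[2,4-bis(benzyloxy)-6-pentylphenoxy]benzoic acid; 11 pentanal (3 equiv)
Product: 13 (3S)-5-(benzyloxy)-7-[2,4-bis(benzyloxy)-6-pentylphenoxy]-3-butyl-2-benzofuran-1(3H)-one, via hydroxy acid 12 (not isolated)
Conditions: [CpxRhI2]2 (2.5 mol %, whichever enantiomer leads to the (S)-phthalide), AgSbF6 (10 mol %), CsO2CCMe3 (20 mol %), pentanal added over 6 h, ClCH2CH2Cl/(CF3)2CHOH 4:1, 45 °C; then TsOH·H2O (5 mol %), rt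
Reagents that add atoms: none
Why: Proposed new method: an enantioselective carboxylate-directed ortho C–H addition of a benzoic acid to an unactivated aliphatic aldehyde with lactonization in the flask, run by a cationic chiral cyclopentadienyl complex of trivalent rhodium; the carboxylate of 10 binds rhodium and pivalate-assisted concerted metalation–deprotonation at C6 of ring B (the only ortho C–H) gives a five-membered rhodacycle whose aryl–Rh bond is nucleophilic, pentanal (polarized by hydrogen bonding to the fluorinated alcohol) binds in the one open quadrant left by the binaphthyl wall and a methoxy arm of Cpx with its butyl chain turned away from the ligand so that, with the chosen catalyst enantiomer, the aryl group migrates to the Re face and gives the (S)-alkoxide, and protonolysis by a further molecule of 10 followed by fast lactonization of 12 to 13 with loss of water takes the alcohol out of the retro-addition equilibrium and so fixes yield and ee; the closest known reaction types are the racemic annulations of benzoic acids or benzimidates with aldehydes to phthalides catalysed by [Cp*RhCl2]2 with AgSbF6 and the enantioselective C–H additions to polar double bonds catalysed by chiral cyclopentadienyl complexes of trivalent rhodium.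

**Step 8**
Reactants: 13 (3S)-5-(benzyloxy)-7-[2,4-bis(benzyloxy)-6-pentylphenoxy]-3-butyl-2-benzofuran-1(3H)-one
Product: 14 (3S)-3-butyl-7-(2,4-dihydroxy-6-pentylphenoxy)-5-hydroxy-2-benzofuran-1(3H)-one
Conditions: H2 (1 atm), 10 % Pd/C, EtOAc, rt
Reagents that add atoms: none
Why: hydrogenolysis of the three benzyl aryl ethers under neutral conditions; the lactone C–O bond at the stereocentre sits meta to both ring oxygens and is not activated, so it and the (S)-configuration are kept.

**Step 9**
Reactants: 14 (3S)-3-butyl-7-(2,4-dihydroxy-6-pentylphenoxy)-5-hydroxy-2-benzofuran-1(3H)-one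
Product: 15 2-(2,4-dihydroxy-6-pentylphenoxy)-4-hydroxy-6-[(1S)-1-hydroxypentyl]benzoic acid (CNP0272660.1)
Conditions: LiOH (6 equiv), degassed THF/H2O 1:1, Ar, rt; then 0.5 M HCl, EtOAc, 0 °C, to pH 3–4, fast extraction, evaporation below 25 °C
Reagents that add atoms: lithium hydroxide, [Li+].[OH-]
Why: lactone saponification by acyl–oxygen cleavage leaves the C–O bond at the stereocentre intact (configuration retained), and cold, mild acidification frees the hydroxy acid before it can close again to the phthalide.

**Compound list**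
1 | olivetol (5-pentylbenzene-1,3-diol) | CCCCCc1cc(O)cc(O)c1 | starting material
2 | 1,3-bis(benzyloxy)-5-pentylbenzene | CCCCCc1cc(OCc2ccccc2)cc(OCc2ccccc2)c1 | intermediate
3 | N-[2,4-bis(benzyloxy)-6-pentylbenzylidene]-N-methylmethanaminium chloride | CCCCCc1cc(OCc2ccccc2)cc(OCc2ccccc2)c1C=[N+](C)C.[Cl-] | intermediate
4 | 2,4-bis(benzyloxy)-6-pentylbenzaldehyde | CCCCCc1cc(OCc2ccccc2)cc(OCc2ccccc2)c1C=O | intermediate
5 | 2,4-bis(benzyloxy)-6-pentylphenyl formate | CCCCCc1cc(OCc2ccccc2)cc(OCc2ccccc2)c1OC=O | intermediate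
6 | 2,4-bis(benzyloxy)-6-pentylphenol | CCCCCc1cc(OCc2ccccc2)cc(OCc2ccccc2)c1O | intermediate
7 | 2-bromo-4-hydroxybenzoic acid | OC(=O)c1ccc(O)cc1Br | starting material
8 | benzyl 4-(benzyloxy)-2-bromobenzoate | O=C(OCc1ccccc1)c1ccc(OCc2ccccc2)cc1Br | intermediate
9 | benzyl 4-(benzyloxy)-2-[2,4-bis(benzyloxy)-6-pentylphenoxy]benzoate | CCCCCc1cc(OCc2ccccc2)cc(OCc2ccccc2)c1Oc1cc(OCc2ccccc2)ccc1C(=O)OCc1ccccc1 | intermediate
10 | 4-(benzyloxy)-2-[2,4-bis(benzyloxy)-6-pentylphenoxy]benzoic acid | CCCCCc1cc(OCc2ccccc2)cc(OCc2ccccc2)c1Oc1cc(OCc2ccccc2)ccc1C(=O)O | intermediate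
11 | pentanal | CCCCC=O | starting material
12 | 4-(benzyloxy)-2-[2,4-bis(benzyloxy)-6-pentylphenoxy]-6-[(1S)-1-hydroxypentyl]benzoic acid | CCCC[C@H](O)c1cc(OCc2ccccc2)cc(Oc2c(CCCCC)cc(OCc3ccccc3)cc2OCc2ccccc2)c1C(=O)O | intermediate
13 | (3S)-5-(benzyloxy)-7-[2,4-bis(benzyloxy)-6-pentylphenoxy]-3-butyl-2-benzofuran-1(3H)-one | CCCC[C@@H]1OC(=O)c2c1cc(OCc1ccccc1)cc2Oc1c(CCCCC)cc(OCc2ccccc2)cc1OCc1ccccc1 | intermediate
14 | (3S)-3-butyl-7-(2,4-dihydroxy-6-pentylphenoxy)-5-hydroxy-2-benzofuran-1(3H)-one | CCCC[C@@H]1OC(=O)c2c1cc(O)cc2Oc1c(CCCCC)cc(O)cc1O | intermediate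
15 | 2-(2,4-dihydroxy-6-pentylphenoxy)-4-hydroxy-6-[(1S)-1-hydroxypentyl]benzoic acid | CCCCCc1cc(O)cc(O)c1Oc1cc(O)cc([C@@H](O)CCCC)c1C(=O)O | target

**Totals**
Total step count: 9. Longest linear sequence: 8 steps (steps 1, 2, 3, 5, 6, 7, 8, 9 from olivetol 1).

**Steps most likely to fail**

Step 7 (the proposed new step). The risks are that the aldehyde does not insert at a temperature low enough for good ee, that reversible addition erodes the ee, and that pentanal undergoes aldol self-condensation. The fallback uses known chemistry, sets out from phenol 6 and comes back at 13, leaving out 8 to 12. Commercial 3,5-bis(benzyloxy)benzaldehyde (O=Cc1cc(OCc2ccccc2)cc(OCc2ccccc2)c1) is treated with Bu2Zn and catalytic (−)-DAIB in toluene at 0 °C (amino-alcohol-catalysed alkylzinc addition to the Si face) to give (1S)-1-[3,5-bis(benzyloxy)phenyl]pentan-1-ol F2. NBS in MeCN at 0 °C brominates para to one benzyloxy group and next to the side chain to give (1S)-1-[3,5-bis(benzyloxy)-2-bromophenyl]pentan-1-ol F3. Bromine–lithium exchange with n-BuLi (2.2 equiv, THF, −78 °C), CO2 and acidic work-up close the lactone to (3S)-5,7-bis(benzyloxy)-3-butyl-2-benzofuran-1(3H)-one F4. MgBr2·OEt2 in toluene/Et2O at 80 °C removes only the benzyl group chelated to the lactone carbonyl and gives (3S)-5-(benzyloxy)-3-butyl-7-hydroxy-2-benzofuran-1(3H)-one F5. Tf2O and pyridine in CH2Cl2 at 0 °C give (1S)-6-(benzyloxy)-1-butyl-3-oxo-1,3-dihydro-2-benzofuran-4-yl trifluoromethanesulfonate F6. Palladium-catalysed C–O coupling of F6 with phenol 6 (Pd(OAc)2, tBuXPhos, K3PO4, toluene, 100 °C) then gives 13.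

Step 5 (Ullmann coupling of a phenol with two ortho substituents). The risks are slow coupling and reduction of the bromide. The fallback sets out from phenol 6 and comes back at acid 10, leaving out 8 and 9. Phenol 6 is heated with commercial 4-(benzyloxy)-2-fluorobenzaldehyde (O=Cc1ccc(OCc2ccccc2)cc1F) and K2CO3 in DMF at 120 °C, a nucleophilic aromatic substitution activated by the ortho formyl group, to give 4-(benzyloxy)-2-[2,4-bis(benzyloxy)-6-pentylphenoxy]benzaldehyde F1. Pinnick oxidation (NaClO2, NaH2PO4, excess 2-methyl-2-butene, t-BuOH/H2O, rt) turns F1 into 10.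

Step 9 (isolation of the free hydroxy acid). The risks are re-closure to the phthalide on acidification and air oxidation or Smiles-type rearrangement of the polyphenolate in base. The fallback sets out from 13 and comes back at target 15, leaving out 14. Phthalide 13 is opened with LiOH in THF/H2O at rt while all phenols are still benzylated, giving the lithium salt of 12. After evaporation the carboxylate is alkylated with BnBr in DMF at rt to give benzyl 4-(benzyloxy)-2-[2,4-bis(benzyloxy)-6-pentylphenoxy]-6-[(1S)-1-hydroxypentyl]benzoate F7, which is used crude and without heating. Hydrogenolysis of all four benzyl groups (H2, 10 % Pd/C, EtOAc, rt) then releases 15 under neutral conditions with no acidification.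

**Further compounds**
F1 | step 5 | 4-(benzyloxy)-2-[2,4-bis(benzyloxy)-6-pentylphenoxy]benzaldehyde | CCCCCc1cc(OCc2ccccc2)cc(OCc2ccccc2)c1Oc1cc(OCc2ccccc2)ccc1C=O
F2 | step 7 | (1S)-1-[3,5-bis(benzyloxy)phenyl]pentan-1-ol | CCCC[C@H](O)c1cc(OCc2ccccc2)cc(OCc2ccccc2)c1
F3 | step 7 | (1S)-1-[3,5-bis(benzyloxy)-2-bromophenyl]pentan-1-ol | CCCC[C@H](O)c1cc(OCc2ccccc2)cc(OCc2ccccc2)c1Br
F4 | step 7 | (3S)-5,7-bis(benzyloxy)-3-butyl-2-benzofuran-1(3H)-one | CCCC[C@@H]1OC(=O)c2c1cc(OCc1ccccc1)cc2OCc1ccccc1
F5 | step 7 | (3S)-5-(benzyloxy)-3-butyl-7-hydroxy-2-benzofuran-1(3H)-one | CCCC[C@@H]1OC(=O)c2c1cc(OCc1ccccc1)cc2O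
F6 | step 7 | (1S)-6-(benzyloxy)-1-butyl-3-oxo-1,3-dihydro-2-benzofuran-4-yl trifluoromethanesulfonate | CCCC[C@@H]1OC(=O)c2c1cc(OCc1ccccc1)cc2OS(=O)(=O)C(F)(F)F
F7 | step 9 | benzyl 4-(benzyloxy)-2-[2,4-bis(benzyloxy)-6-pentylphenoxy]-6-[(1S)-1-hydroxypentyl]benzoate | CCCC[C@H](O)c1cc(OCc2ccccc2)cc(Oc2c(CCCCC)cc(OCc3ccccc3)cc2OCc2ccccc2)c1C(=O)OCc1ccccc1
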